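Numbering: C1 = fusion carbon with CH3, C2 = angelate carbon, C3 = CH2, C4 = isopropyl carbinol, C5 = fusion CH, C6 = anisate carbon, C7 = CH2, C8(CH3)=C9, C10 = CH2; ring A = C1–C5, ring B = C1/C5–C10.
Enabling feature: the one alkene of ring B, C8=C9, is separated by the methylenes C7 and C10 from the stereocentres C1, C2, C4, C5 and C6, which all lie on or directly beside ring A, so a finished ring A can carry two alkene arms and ring B can be closed last.
Retrosynthetic cuts: C2–O (angelate), C8=C9 (metathesis), C6–O (anisate), C6–C7 (methallyl addition to a C6 aldehyde), C1–C10 together with C5–C6 (one radical cascade), C4–isopropyl (1,2-addition), C1–CH3 (conjugate addition/dehydrogenation).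
Forward order: ring A is bought as cyclopentenone 1, a temporary oxasilolane ring is fused to C4–C5 in step 5 and oxidised away in step 6, ring B closes in step 10, and the angelate goes on last.
Stereochemistry: only C2 is bought; isopropyl adds anti to the C2 silyl ether (C4), the silicon tether on the C4 oxygen hands C6 to the same face (C5), allyl enters the opposite, convex face (C1), and chelate-controlled addition to the aldehyde sets C6.

Key step: step 10

Remark: 1 is taken as a purchasable enantiopure building block; locants in comments follow the numbering above, locants inside systematic names follow nomenclature rules.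

Step 1
Reactants: 1 (R)-4-(tert-butyldimethylsilyloxy)cyclopent-2-en-1-one; 2 methyllithium
Product: 4 (3R,4R)-4-(tert-butyldimethylsilyloxy)-3-methyl-1-(trimethylsilyloxy)cyclopent-1-ene, via lithium dimethylcuprate 3 (not isolated)
Conditions: MeLi, CuI, Et2O, 0 °C; then 1, Me3SiCl, −78 °C
Reagents that add atoms: methyllithium [Li]C; chlorotrimethylsilane C[Si](C)(C)Cl
Why: Gilman cuprate 1,4-addition accelerated by Me3SiCl places the future C1 methyl group on the β-carbon anti to the bulky silyl ether (a centre erased again in step 2), and O-silylation traps the enolate regiospecifically so that the β-silyloxy group cannot be eliminated.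

Step 2
Reactants: 4 (3R,4R)-4-(tert-butyldimethylsilyloxy)-3-methyl-1-(trimethylsilyloxy)cyclopent-1-ene
Product: 5 (R)-4-(tert-butyldimethylsilyloxy)-3-methylcyclopent-2-en-1-one
Conditions: Pd(OAc)2 (10 mol %), O2 (1 atm), DMSO, rt
Reagents that add atoms: none
Why: In this Saegusa–Ito oxidation divalent palladium takes up the enol silane, β-hydride elimination of the only available hydrogen (on the methyl-bearing carbon) restores the enone in β-methylated form, O2 reoxidises the zerovalent palladium, and the C2 stereocentre takes no part.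

Step 3
Reactants: 5 (R)-4-(tert-butyldimethylsilyloxy)-3-methylcyclopent-2-en-1-one; 6 isopropylmagnesium chloride
Product: 8 (1R,4R)-4-(tert-butyldimethylsilyloxy)-1-isopropyl-3-methylcyclopent-2-en-1-ol (hydroxyl cis to the silyl ether), via isopropylcerium dichloride 7 (not isolated)
Conditions: CeCl3, i-PrMgCl, THF, −78 °C; then 5, −78 to 0 °C
Reagents that add atoms: isopropylmagnesium chloride CC(C)[Mg]Cl
Why: Organocerium 1,2-addition is weakly basic and oxophilic, so enolisation, β-hydride reduction and 1,4-addition are avoided, and the reagent should attack the flat cyclopentenone opposite the C2 silyl ether (the sense known from Luche reduction of 4-silyloxycyclopentenones to cis products), which sets C4 with its hydroxyl cis to the C2 oxygen.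

Step 4
Reactants: 8 (1R,4R)-4-(tert-butyldimethylsilyloxy)-1-isopropyl-3-methylcyclopent-2-en-1-ol; 9 (bromomethyl)chlorodimethylsilane
Product: 10 (1R,4R)-1-[(bromomethyl)dimethylsilyloxy]-4-(tert-butyldimethylsilyloxy)-1-isopropyl-3-methylcyclopent-2-ene
Conditions: BrCH2SiMe2Cl, imidazole, DMAP (cat.), CH2Cl2, 0 °C to rt
Reagents that add atoms: (bromomethyl)chlorodimethylsilane C[Si](C)(Cl)CBr
Why: O-silylation of a tertiary alcohol with a small chlorosilane of trimethylsilyl size under imidazole/DMAP catalysis is routine, the basic medium spares the ionisable tertiary allylic carbinol, and no stereocentre changes.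

Step 5
Reactants: 10 (1R,4R)-1-[(bromomethyl)dimethylsilyloxy]-4-(tert-butyldimethylsilyloxy)-1-isopropyl-3-methylcyclopent-2-ene; 11 allyltributylstannane
Product: 12 (3aR,4R,5R,6aR)-4-allyl-5-(tert-butyldimethylsilyloxy)-6a-isopropyl-2,2,4-trimethylhexahydro-2H-cyclopenta[d][1,2]oxasilole (cis-fused; O–SiMe2–C6H2 bridges C4 and C5; allyl on C1 anti to that bridge)
Conditions: Bu3SnCH2CH=CH2 (excess), AIBN, PhH, 80 °C
Reagents that add atoms: allyltributylstannane C=CC[Sn](CCCC)(CCCC)CCCC
Why: This is a silicon-tethered radical cyclisation ended by a Keck allylation, in which bromine abstraction gives an α-silyl radical that can reach C5 only from the face of the C4 oxygen and closes 5-exo to the cis-fused oxasilolane (sets C5), after which the tertiary C1 radical is captured by the allylstannane on the convex face, anti to both the new ring and the C2 silyl ether (sets C1), with release of the chain-carrying stannyl radical.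

Step 6
Reactants: 12 cis-fused oxasilolane
Product: 13 (1R,2S,3R,4R)-3-allyl-4-(tert-butyldimethylsilyloxy)-2-(hydroxymethyl)-1-isopropyl-3-methylcyclopentan-1-ol
Conditions: 30% H2O2, KF, KHCO3, THF/MeOH, rt
Reagents that add atoms: hydrogen peroxide OO
Why: Tamao–Fleming oxidation of the alkoxysilane turns the C6–Si bond into C6–OH and frees the C4 hydroxyl without touching a ring stereocentre, and basic peroxide leaves the unactivated allyl alkene and the hindered secondary silyl ether alone.

Step 7
Reactants: 13 (1R,2S,3R,4R)-3-allyl-4-(tert-butyldimethylsilyloxy)-2-(hydroxymethyl)-1-isopropyl-3-methylcyclopentan-1-ol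
Product: 14 (1R,2R,3R,5R)-2-allyl-3-(tert-butyldimethylsilyloxy)-5-hydroxy-5-isopropyl-2-methylcyclopentane-1-carbaldehyde
Conditions: TEMPO (cat.), PhI(OAc)2, CH2Cl2, rt
Reagents that add atoms: none
Why: Oxoammonium oxidation picks the primary alcohol, cannot touch the tertiary one and stops at the aldehyde in the absence of water, and C5 already holds its more stable configuration (formyl trans to isopropyl and allyl), so epimerisation is no threat.

Step 8
Reactants: 14 (1R,2R,3R,5R)-2-allyl-3-(tert-butyldimethylsilyloxy)-5-hydroxy-5-isopropyl-2-methylcyclopentane-1-carbaldehyde; 15 2-methylallylmagnesium chloride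
Product: 16 (1R,2S,3R,4R)-3-allyl-4-(tert-butyldimethylsilyloxy)-2-[(1S)-1-hydroxy-3-methylbut-3-en-1-yl]-1-isopropyl-3-methylcyclopentan-1-ol
Conditions: CH2=C(CH3)CH2MgCl (3 equiv), THF, −78 °C
Reagents that add atoms: 2-methylallylmagnesium chloride CC(=C)C[Mg]Cl
Why: In this chelation-controlled Grignard addition the first equivalent forms the C4 magnesium alkoxide, which binds the aldehyde oxygen in a six-membered chelate cis-fused to ring A whose inner face is covered by the C1 methyl group, so the methallyl group should enter from the outer face and give the 6S carbinol, the sense also predicted by the Felkin–Anh model with C1 as the large substituent.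

Step 9
Reactants: 16 (1R,2S,3R,4R)-3-allyl-4-(tert-butyldimethylsilyloxy)-2-[(1S)-1-hydroxy-3-methylbut-3-en-1-yl]-1-isopropyl-3-methylcyclopentan-1-ol; 17 4-methoxybenzoyl chloride
Product: 18 (1S)-1-[(1S,2R,3R,5R)-2-allyl-3-(tert-butyldimethylsilyloxy)-5-hydroxy-5-isopropyl-2-methylcyclopentyl]-3-methylbut-3-en-1-yl 4-methoxybenzoate
Conditions: 4-MeOC6H4COCl, Et3N, DMAP, CH2Cl2, 0 °C to rt
Reagents that add atoms: 4-methoxybenzoyl chloride COc1ccc(cc1)C(Cl)=O
Why: DMAP-catalysed acylation separates the secondary C6 alcohol from the tertiary, isopropyl-flanked C4 alcohol on steric grounds and leaves every stereocentre as it is.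

Step 10
Reactants: 18 ring A diene (C2 silyl ether, free C4 carbinol, C6 anisate)
Product: 19 (1R,3R,3aS,4S,8aR)-1-(tert-butyldimethylsilyloxy)-3-hydroxy-3-isopropyl-6,8a-dimethyl-1,2,3,3a,4,5,8,8a-octahydroazulen-4-yl 4-methoxybenzoate
Conditions: second-generation Grubbs catalyst (H2IMes)(PCy3)Cl2Ru=CHPh (5–10 mol %), CH2Cl2 (2 mM), reflux
Reagents that add atoms: none
Why: The ruthenium benzylidene first exchanges with the unhindered monosubstituted alkene of the C1 allyl arm, the new alkylidene at C9 adds across the 1,1-disubstituted alkene at C8 in a [2+2] step, and cycloreversion of the ruthenacyclobutane forms C8=C9 and hands on a methylidene that leaves as ethene. The closest known reaction type is ring-closing metathesis of a terminal alkene with a 1,1-disubstituted alkene to a trisubstituted cycloheptene, which is established for hydroazulene terpenoids. Ring B closes as a seven-membered ring by intramolecular metallacycle formation between two arms that stand trans on the neighbouring carbons C1 and C5, so the trans-fused bicyclo[5.3.0]decene should form directly. No stereocentre is made, and C1, C2, C4, C5 and C6 are each at least one saturated carbon away from the reacting alkenes and stay untouched. The step needs chemoselectivity and Z geometry: 18 holds only these two alkenes, high dilution holds back cross-metathesis between allyl arms, and a seven-membered ring can hold only the Z alkene. The free tertiary hydroxyl, the aryl ester and the silyl ether are all groups this catalyst tolerates.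

Step 11
Reactants: 19 bicyclic C2 silyl ether
Product: 20 (1R,3R,3aS,4S,8aR)-1,3-dihydroxy-3-isopropyl-6,8a-dimethyl-1,2,3,3a,4,5,8,8a-octahydroazulen-4-yl 4-methoxybenzoate
Conditions: HF·pyridine, pyridine, THF, 0 °C to rt
Reagents that add atoms: none
Why: Fluoride-mediated desilylation is driven by the strong Si–F bond, and buffered HF·pyridine is neither basic enough to move or cleave the aryl ester nor acidic enough to protonate the trisubstituted alkene or ionise the C4 carbinol.

Step 12
Reactants: 20 bicyclic C2 alcohol; 21 angelic acid ((Z)-2-methylbut-2-enoic acid)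
Product: 23 CNP0204191.1 (target), via angelic 2,4,6-trichlorobenzoic anhydride 22 (not isolated)
Conditions: 21, 2,4,6-Cl3C6H2COCl, Et3N, PhMe, rt; then 20, 80 °C
Reagents that add atoms: angelic acid C/C=C(/C)C(=O)O
Why: In this Yamaguchi-type mixed-anhydride esterification run without a nucleophilic amine catalyst the secondary C2 alcohol attacks the less hindered angeloyl carbonyl of 22, no acylpyridinium species open to reversible conjugate addition is formed so the Z alkene should not drift to the tiglate, and the tertiary C4 hydroxyl stays free.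

Compound list
1 | (R)-4-(tert-butyldimethylsilyloxy)cyclopent-2-en-1-one | CC(C)(C)[Si](C)(C)O[C@@H]1CC(=O)C=C1 | starting material
2 | methyllithium | [Li]C | starting material
3 | lithium dimethylcuprate | [Li+].C[Cu-]C | intermediate
4 | (3R,4R)-4-(tert-butyldimethylsilyloxy)-3-methyl-1-(trimethylsilyloxy)cyclopent-1-ene | CC(C)(C)[Si](C)(C)O[C@@H]1CC(O[Si](C)(C)C)=C[C@H]1C | intermediate
5 | (R)-4-(tert-butyldimethylsilyloxy)-3-methylcyclopent-2-en-1-one | CC(C)(C)[Si](C)(C)O[C@@H]1CC(=O)C=C1C | intermediate
6 | isopropylmagnesium chloride | CC(C)[Mg]Cl | starting material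
7 | isopropylcerium dichloride | CC(C)[Ce](Cl)Cl | intermediate
8 | (1R,4R)-4-(tert-butyldimethylsilyloxy)-1-isopropyl-3-methylcyclopent-2-en-1-ol | CC(C)(C)[Si](C)(C)O[C@@H]1C[C@@](O)(C(C)C)C=C1C | intermediate
9 | (bromomethyl)chlorodimethylsilane | C[Si](C)(Cl)CBr | starting material
10 | (1R,4R)-1-[(bromomethyl)dimethylsilyloxy]-4-(tert-butyldimethylsilyloxy)-1-isopropyl-3-methylcyclopent-2-ene | CC(C)(C)[Si](C)(C)O[C@@H]1C[C@@](O[Si](C)(C)CBr)(C(C)C)C=C1C | intermediate
11 | allyltributylstannane | C=CC[Sn](CCCC)(CCCC)CCCC | starting material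
12 | (3aR,4R,5R,6aR)-4-allyl-5-(tert-butyldimethylsilyloxy)-6a-isopropyl-2,2,4-trimethylhexahydro-2H-cyclopenta[d][1,2]oxasilole | CC(C)(C)[Si](C)(C)O[C@@H]1C[C@]2(C(C)C)O[Si](C)(C)C[C@@H]2[C@@]1(C)CC=C | intermediate
13 | (1R,2S,3R,4R)-3-allyl-4-(tert-butyldimethylsilyloxy)-2-(hydroxymethyl)-1-isopropyl-3-methylcyclopentan-1-ol | CC(C)(C)[Si](C)(C)O[C@@H]1C[C@@](O)(C(C)C)[C@H](CO)[C@@]1(C)CC=C | intermediate
14 | (1R,2R,3R,5R)-2-allyl-3-(tert-butyldimethylsilyloxy)-5-hydroxy-5-isopropyl-2-methylcyclopentane-1-carbaldehyde | CC(C)(C)[Si](C)(C)O[C@@H]1C[C@@](O)(C(C)C)[C@H](C=O)[C@@]1(C)CC=C | intermediate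
15 | 2-methylallylmagnesium chloride | CC(=C)C[Mg]Cl | starting material
16 | (1R,2S,3R,4R)-3-allyl-4-(tert-butyldimethylsilyloxy)-2-[(1S)-1-hydroxy-3-methylbut-3-en-1-yl]-1-isopropyl-3-methylcyclopentan-1-ol | CC(C)(C)[Si](C)(C)O[C@@H]1C[C@@](O)(C(C)C)[C@H]([C@@H](O)CC(C)=C)[C@@]1(C)CC=C | intermediate
17 | 4-methoxybenzoyl chloride | COc1ccc(cc1)C(Cl)=O | starting material
18 | (1S)-1-[(1S,2R,3R,5R)-2-allyl-3-(tert-butyldimethylsilyloxy)-5-hydroxy-5-isopropyl-2-methylcyclopentyl]-3-methylbut-3-en-1-yl 4-methoxybenzoate | CC(C)(C)[Si](C)(C)O[C@@H]1C[C@@](O)(C(C)C)[C@H]([C@@H](OC(=O)c2ccc(OC)cc2)CC(C)=C)[C@@]1(C)CC=C | intermediate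
19 | (1R,3R,3aS,4S,8aR)-1-(tert-butyldimethylsilyloxy)-3-hydroxy-3-isopropyl-6,8a-dimethyl-1,2,3,3a,4,5,8,8a-octahydroazulen-4-yl 4-methoxybenzoate | CC(C)(C)[Si](C)(C)O[C@@H]1C[C@@](O)(C(C)C)[C@@H]2[C@@H](OC(=O)c3ccc(OC)cc3)CC(C)=CC[C@]21C | intermediate
20 | (1R,3R,3aS,4S,8aR)-1,3-dihydroxy-3-isopropyl-6,8a-dimethyl-1,2,3,3a,4,5,8,8a-octahydroazulen-4-yl 4-methoxybenzoate | O[C@@H]1C[C@@](O)(C(C)C)[C@@H]2[C@@H](OC(=O)c3ccc(OC)cc3)CC(C)=CC[C@]21C | intermediate
21 | angelic acid, (Z)-2-methylbut-2-enoic acid | C/C=C(/C)C(=O)O | starting material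
22 | angelic 2,4,6-trichlorobenzoic anhydride | C/C=C(/C)C(=O)OC(=O)c1c(Cl)cc(Cl)cc1Cl | intermediate
23 | CNP0204191.1, (1R,3R,3aS,4S,8aR)-3-hydroxy-3-isopropyl-6,8a-dimethyl-1-{[(Z)-2-methylbut-2-enoyl]oxy}-1,2,3,3a,4,5,8,8a-octahydroazulen-4-yl 4-methoxybenzoate | C/C=C(/C)C(=O)O[C@@H]1C[C@@](O)(C(C)C)[C@@H]2[C@@H](OC(=O)c3ccc(OC)cc3)CC(C)=CC[C@]21C | target

Total step count: 12. Longest linear sequence: 12 steps, from 1 to 23.

Steps most likely to fail

Step 5. Capture of the crowded tertiary C1 radical by the allylstannane may be too slow to carry the chain. The radical would then be lost through hydrogen abstraction or disproportionation. The α-silyl radical could also be allylated before it cyclises.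

The fallback is a polar sequence that sets out from enone 5. Conjugate addition of allylcopper (CH2=CHCH2MgBr, CuBr·SMe2, LiCl, Me3SiCl, THF, −78 °C) anti to the silyl ether should give (3R,4R)-3-allyl-4-(tert-butyldimethylsilyloxy)-3-methyl-1-(trimethylsilyloxy)cyclopent-1-ene F1. A Mukaiyama aldol reaction with aqueous formaldehyde under Yb(OTf)3 catalysis then leads to (2S,3R,4R)-3-allyl-4-(tert-butyldimethylsilyloxy)-2-(hydroxymethyl)-3-methylcyclopentan-1-one F2. In that aldol the enol silane faces differ only by methyl against allyl, so face selection at C5 is weakly biased and the C5 epimers would have to be separated. Addition of excess CeCl3/i-PrMgCl anti to the C5 substituent returns to the route at diol 13.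

Step 10. The bulky anisate next to the 1,1-disubstituted alkene may slow the ring-closing event. Cross-metathesis between allyl arms, alkene migration or catalyst decay could then take over.

The fallback closes ring B one step earlier and sets out from diol 16. The small, hydrogen-bonded C6 hydroxyl should leave the methallyl arm more accessible. Metathesis with the same ruthenium carbene should give (1R,3R,3aS,4S,8aR)-1-(tert-butyldimethylsilyloxy)-3-isopropyl-6,8a-dimethyl-1,2,3,3a,4,5,8,8a-octahydroazulene-3,4-diol F3. Selective acylation of its secondary C6 hydroxyl with 17 (Et3N, DMAP) comes back to the route at 19.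

Step 12. The C2 alcohol sits next to the quaternary C1 and may acylate slowly. Long heating gives the acyl donor time to isomerise from Z to E.

The fallback builds the Z alkene on the ester and sets out from 20. Esterification with 2-[bis(2,2,2-trifluoroethoxy)phosphoryl]propanoic acid (EDC, DMAP, CH2Cl2), which has no alkene to isomerise, should give the C2 2-[bis(2,2,2-trifluoroethoxy)phosphoryl]propanoate of 20 F4. This ester would be a mixture at the phosphonate carbon. Z-selective Still–Gennari olefination with acetaldehyde (KN(SiMe3)2, 18-crown-6, THF, −78 °C) comes back to the route at 23.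

Further compounds
F1 | step 5 | (3R,4R)-3-allyl-4-(tert-butyldimethylsilyloxy)-3-methyl-1-(trimethylsilyloxy)cyclopent-1-ene | CC(C)(C)[Si](C)(C)O[C@@H]1CC(O[Si](C)(C)C)=C[C@@]1(C)CC=C
F2 | step 5 | (2S,3R,4R)-3-allyl-4-(tert-butyldimethylsilyloxy)-2-(hydroxymethyl)-3-methylcyclopentan-1-one | CC(C)(C)[Si](C)(C)O[C@@H]1CC(=O)[C@H](CO)[C@@]1(C)CC=C
F3 | step 10 | (1R,3R,3aS,4S,8aR)-1-(tert-butyldimethylsilyloxy)-3-isopropyl-6,8a-dimethyl-1,2,3,3a,4,5,8,8a-octahydroazulene-3,4-diol | CC(C)(C)[Si](C)(C)O[C@@H]1C[C@@](O)(C(C)C)[C@@H]2[C@@H](O)CC(C)=CC[C@]21C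
F4 | step 12 | C2 2-[bis(2,2,2-trifluoroethoxy)phosphoryl]propanoate of 20 | CC(C(=O)O[C@@H]1C[C@@](O)(C(C)C)[C@@H]2[C@@H](OC(=O)c3ccc(OC)cc3)CC(C)=CC[C@]21C)P(=O)(OCC(F)(F)F)OCC(F)(F)F
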